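**Retrosynthetic overview**

1. Locants: the 11-membered carbocycle is numbered C1 (carbinol carbon carrying the senecioate), C2=C3 (cis), C4 (quaternary), C5, C6=C7 (CHO on C7), C8, C9, C10 (oxirane CH), C11 (oxirane C–CH3). End game: enal by allylic oxidation, senecioate by Mitsunobu inversion of the erythro epoxy alcohol 24, carbinol by reduction of the C1 ketone 23.
2. Key disconnection: the oxirane C10–C11 bond, made by an intramolecular Darzens condensation of the acyclic (Z)-α-chloro enone aldehyde 21. The enabling feature is that the methyl-bearing oxirane carbon C11 lies α to the oxygenated C1: with C1 as a ketone, C11 is the only enolisable carbon (C2 is olefinic, C4 quaternary) and C10 is an aldehyde carbon, while the two cis ring olefins C2=C3 and C6=C7 fold the chain.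
3. Ring order: no ring before step 16; there the 11-membered carbocycle closes first (aldol C10–C11 bond) and the oxirane second (C11–O bond) in the same operation, creating C10 and C11 together.
4. Seco chain 21: C1/C11/CH3 from 2-chloropropanal (17) by acetylide addition and Lindlar reduction (Z-C2=C3); C6=C7 by E-selective Wittig reaction of the C2–C6 aldehyde 9 with the C7–C10 ylide 13; side chain by cross-metathesis with 2-methylbut-3-en-2-ol (5).
5. C4: two face-selective enolate alkylations (allyl, then methyl) of (S)-5-(trityloxymethyl)dihydrofuran-2(3H)-one (1); its carbonyl carbon becomes C3 and its carbinol carbon becomes C6 after glycol cleavage, which removes the directing stereocentre.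

Key step: step 16

Remark: 2-chloropropanal (17) is used as the racemate, and the CHCl and CHOH centres of 18–20 (and the CHCl centre of 21) are left undefined, because C1 becomes a ketone and C11 an enolate carbon before the key step.

**Route**

Step 1
Reactants: 1 (S)-5-(trityloxymethyl)dihydrofuran-2(3H)-one
Product: 2 (3R,5S)-3-allyl-5-(trityloxymethyl)dihydrofuran-2(3H)-one
Conditions: LDA, THF, −78 °C; allyl bromide, −78 → −40 °C
Reagents that add atoms: allyl bromide, C=CCBr
Why: Lithium enolate alkylation of a γ-substituted butyrolactone, which should occur anti to the bulky CH2OTr group (1,3-induction) to give mainly the trans lactone; the C3 configuration is erased again in step 2.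

Step 2
Reactants: 2 (3R,5S)-3-allyl-5-(trityloxymethyl)dihydrofuran-2(3H)-one
Product: 3 (3S,5S)-3-allyl-3-methyl-5-(trityloxymethyl)dihydrofuran-2(3H)-one
Conditions: LDA, THF, −78 °C; MeI, DMPU, −78 → −30 °C
Reagents that add atoms: iodomethane, CI
Why: Second enolate alkylation, in which the planar α-allyl enolate should be methylated on the face anti to CH2OTr, so that methyl ends up trans and allyl cis to the C5 substituent; this sets the quaternary stereocentre (C4 of the target, S).

Step 3
Reactants: 3 (3S,5S)-3-allyl-3-methyl-5-(trityloxymethyl)dihydrofuran-2(3H)-one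
Product: 4 (3S,5S)-3-allyl-5-(hydroxymethyl)-3-methyldihydrofuran-2(3H)-one
Conditions: CSA (cat.), MeOH/CH2Cl2, rt
Reagents that add atoms: none
Why: Acid-catalysed SN1 solvolysis of the trityl ether, placed before the acid-labile tertiary allylic alcohol is introduced.

Step 4
Reactants: 4 (3S,5S)-3-allyl-5-(hydroxymethyl)-3-methyldihydrofuran-2(3H)-one; 5 2-methylbut-3-en-2-ol
Product: 6 (3S,5S)-5-(hydroxymethyl)-3-[(2E)-4-hydroxy-4-methylpent-2-en-1-yl]-3-methyldihydrofuran-2(3H)-one
Conditions: second-generation Grubbs catalyst (5 mol %), 5 (6 equiv), CH2Cl2, 40 °C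
Reagents that add atoms: none
Why: Olefin cross-metathesis of a terminal olefin with a hindered tertiary allylic alcohol used in excess should give the E olefin under thermodynamic control; it is run at the lactone stage because the later C5–C6=C7 arm would ring-close onto the allyl group.

Step 5
Reactants: 6 (3S,5S)-5-(hydroxymethyl)-3-[(2E)-4-hydroxy-4-methylpent-2-en-1-yl]-3-methyldihydrofuran-2(3H)-one
Product: 7 (3S,5S)-5-(hydroxymethyl)-3-[(2E)-4-hydroxy-4-methylpent-2-en-1-yl]-3-methyltetrahydrofuran-2-ol (lactol)
Conditions: DIBAL-H (3.5 equiv), CH2Cl2, −78 °C; Rochelle salt work-up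
Reagents that add atoms: none
Why: DIBAL-H reduction of a γ-lactone stops at the aluminium hemiacetal at −78 °C and should give the lactol on work-up.

Step 6
Reactants: 7 (3S,5S)-5-(hydroxymethyl)-3-[(2E)-4-hydroxy-4-methylpent-2-en-1-yl]-3-methyltetrahydrofuran-2-ol (lactol)
Product: 8 (2S,4S,6E)-4-ethynyl-4,8-dimethylnon-6-ene-1,2,8-triol
Conditions: dimethyl (1-diazo-2-oxopropyl)phosphonate, K2CO3, MeOH, 0 °C → rt
Reagents that add atoms: dimethyl (1-diazo-2-oxopropyl)phosphonate (Ohira–Bestmann reagent), CC(=O)C(=[N+]=[N-])P(=O)(OC)OC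
Why: Seyferth–Gilbert homologation with the Ohira–Bestmann reagent on the non-enolisable α-quaternary hydroxy aldehyde that is in equilibrium with the lactol should give the terminal alkyne and release the former ring oxygen as the secondary alcohol of a 1,2-diol.

Step 7
Reactants: 8 (2S,4S,6E)-4-ethynyl-4,8-dimethylnon-6-ene-1,2,8-triol
Product: 9 (3S,5E)-3-ethynyl-7-hydroxy-3,7-dimethyloct-5-enal
Conditions: NaIO4, THF/pH 7 buffer, 0 °C
Reagents that add atoms: none
Why: Malaprade glycol cleavage removes the stereocentre that steered the alkylations together with its CH2OH carbon and leaves the C6 aldehyde; the tertiary alcohol is not vicinal and is untouched.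

Step 8
Reactants: 10 ethyl (triphenyl-λ5-phosphanylidene)acetate; 11 tert-butyl(3-iodopropoxy)dimethylsilane
Product: 13 ethyl 5-[(tert-butyldimethylsilyl)oxy]-2-(triphenyl-λ5-phosphanylidene)pentanoate, via phosphonium iodide 12 (not isolated)
Conditions: MeCN, reflux; then 1 M NaOH, CH2Cl2, 0 °C
Reagents that add atoms: none
Why: C-alkylation of a stabilised phosphorus ylide by a primary iodide followed by deprotonation of the phosphonium salt gives the α-branched stabilised ylide.

Step 9
Reactants: 9 (3S,5E)-3-ethynyl-7-hydroxy-3,7-dimethyloct-5-enal; 13 ethyl 5-[(tert-butyldimethylsilyl)oxy]-2-(triphenyl-λ5-phosphanylidene)pentanoate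
Product: 14 ethyl (2E,5S,7E)-2-{3-[(tert-butyldimethylsilyl)oxy]propyl}-5-ethynyl-9-hydroxy-5,9-dimethyldeca-2,7-dienoate
Conditions: toluene, 90 °C
Reagents that add atoms: none
Why: Wittig olefination with an α-branched stabilised ylide is E-selective (ester trans to the aldehyde-derived chain), which is the geometry of the C6=C7 olefin with the ring carbons C5 and C8 cis.

Step 10
Reactants: 14 ethyl (2E,5S,7E)-2-{3-[(tert-butyldimethylsilyl)oxy]propyl}-5-ethynyl-9-hydroxy-5,9-dimethyldeca-2,7-dienoate
Product: 15 (2E,5S,7E)-2-{3-[(tert-butyldimethylsilyl)oxy]propyl}-5-ethynyl-5,9-dimethyldeca-2,7-diene-1,9-diol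
Conditions: DIBAL-H (4 equiv), CH2Cl2, −78 °C; Rochelle salt work-up
Reagents that add atoms: none
Why: DIBAL-H 1,2-reduction of the enoate should give the allylic alcohol without changing the olefin geometry or touching the alkyne.

Step 11
Reactants: 15 (2E,5S,7E)-2-{3-[(tert-butyldimethylsilyl)oxy]propyl}-5-ethynyl-5,9-dimethyldeca-2,7-diene-1,9-diol
Product: 16 1-O-(tert-butyldiphenylsilyl) ether of 15 (tertiary alcohol free)
Conditions: TBDPSCl (1.1 equiv), imidazole, CH2Cl2, 0 °C
Reagents that add atoms: tert-butyl(chloro)diphenylsilane (TBDPSCl), CC(C)(C)[Si](Cl)(c1ccccc1)c1ccccc1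
Why: Silylation is selective for the primary allylic alcohol because the tertiary alcohol does not react with TBDPSCl.

Step 12
Reactants: 16 1-O-(tert-butyldiphenylsilyl) ether of 15 (tertiary alcohol free); 17 2-chloropropanal
Product: 18 (4S)-seco-chain propargylic chlorohydrin CH3CHCl–CH(OH)–C≡C–C4 (7-CH2OTBDPS; 10-OTBS; isomer mixture at C1/C11)
Conditions: n-BuLi (2.1 equiv), THF, −78 °C; 17, −78 °C; sat. aq. NH4Cl at −78 °C
Reagents that add atoms: none
Why: 1,2-Addition of a lithium acetylide to an α-chloro aldehyde at −78 °C is faster than closure of the chlorohydrin alkoxide to an oxirane; the two new centres (C1, C11) need no control because both are cleared in steps 15 and 16.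

Step 13
Reactants: 18 (4S)-seco-chain propargylic chlorohydrin CH3CHCl–CH(OH)–C≡C–C4 (7-CH2OTBDPS; 10-OTBS; isomer mixture at C1/C11)
Product: 19 (2Z,4S)-seco-chain allylic chlorohydrin (7-CH2OTBDPS; 10-OTBS)
Conditions: H2 (1 atm), Lindlar catalyst, quinoline, EtOAc, rt
Reagents that add atoms: none
Why: Lindlar semihydrogenation (syn addition of H2) should give the Z olefin C2=C3, while the trisubstituted and E-disubstituted olefins and the C–Cl bond are not reduced.

Step 14
Reactants: 19 (2Z,4S)-seco-chain allylic chlorohydrin (7-CH2OTBDPS; 10-OTBS)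
Product: 20 (2Z,4S)-seco-chain 1,10-diol (7-CH2OTBDPS; 11-chloro)
Conditions: HF·pyridine, pyridine, THF, 0 °C
Reagents that add atoms: none
Why: Buffered HF·pyridine cleaves the primary TBS ether much faster than the TBDPS ether and spares the tertiary allylic alcohol.

Step 15
Reactants: 20 (2Z,4S)-seco-chain 1,10-diol (7-CH2OTBDPS; 11-chloro)
Product: 21 (2Z,4S)-11-chloro-1-oxo seco-chain aldehyde (α-chloro Z-enone with C10 aldehyde; 7-CH2OTBDPS)
Conditions: Dess–Martin periodinane (3 equiv), NaHCO3, CH2Cl2, 0 °C → rt
Reagents that add atoms: none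
Why: Dess–Martin oxidation converts the primary alcohol into the C10 aldehyde and the secondary allylic alcohol into the C1 ketone in one operation; the tertiary alcohol cannot be oxidised and the buffered non-basic medium should keep the Z-enone geometry.

Step 16
Reactants: 21 (2Z,4S)-11-chloro-1-oxo seco-chain aldehyde (α-chloro Z-enone with C10 aldehyde; 7-CH2OTBDPS)
Product: 23 (2Z,4S,6E,10S,11R)-10,11-epoxy macrocyclic enone (C1 ketone; 7-CH2OTBDPS), via chlorohydrin aldolate 22 (not isolated)
Conditions: N-[4-(trifluoromethyl)benzyl]cinchoninium or -cinchonidinium bromide (20 mol %, pseudo-enantiomer giving (10S,11R)-23), LiOH·H2O (4 equiv), n-Bu2O, 4 °C, 21 added over 12 h (final 2 mM)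
Reagents that add atoms: none
Why: Proposed new method: an intramolecular, macrocyclising Darzens condensation under chiral ammonium phase-transfer catalysis, in which the base removes the only acidic C–H of 21 (C11–H; C2 is olefinic and C4 quaternary, so no other enolate or dienolate can form), the α-chloro enolate adds reversibly to the C10 aldehyde, and the aldolate 22 with O⁻ antiperiplanar to Cl is drained irreversibly by SN2 displacement of chloride. The closest known reactions are the intermolecular cinchona-ammonium-catalysed Darzens condensation of α-chloro ketones with aldehydes (including cyclic α-chloro ketones that deliver a fully substituted oxirane carbon) and aldol-type macrocyclisations such as intramolecular Horner–Wadsworth–Emmons and Reformatsky reactions. Two rings close: the 11-membered carbocycle by 11-(enolendo)-exo-trig aldol addition (C10–C11 bond) and then the oxirane by 3-exo-tet substitution (C11–O bond). Both new stereocentres arise here: the trans ring fusion (C9 and C1 on opposite faces of the oxirane) should follow from anti O/Cl closure of the transoid C9–C10–C11–C1 conformer of the equilibrating aldolates, and the absolute sense (10S,11R) is assigned to the chiral ion pair, because the resident stereocentre C4 is remote and nearly symmetric (CH3 versus CH2R) and cannot be relied on. The step needs chemoselectivity, ring closure over oligomerisation and π-face selectivity: the enal is masked as CH2OTBDPS, the β-carbon C3 is neopentylic so conjugate addition and Z/E equilibration of the enone are hindered, the two cis olefins C2=C3 and C6=C7 hold the chain ends together, and the reversible aldol step lets open-chain oligomers revert under high dilution. The catalyst type is chosen by analogy with the intermolecular reaction, and one calibration run settles which of the two pseudo-enantiomeric salts is used.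

Step 17
Reactants: 23 (2Z,4S,6E,10S,11R)-10,11-epoxy macrocyclic enone (C1 ketone; 7-CH2OTBDPS)
Product: 24 (1S,2Z,4S,6E,10S,11S)-erythro epoxy alcohol (7-CH2OTBDPS)
Conditions: Zn(BH4)2, Et2O, −20 °C
Reagents that add atoms: none
Why: Chelation-controlled 1,2-reduction of an α,β-epoxy ketone (zinc bridges the carbonyl and oxirane oxygens and hydride enters on the face away from C10) is the known erythro-selective mode and should set C1 as 1S.

Step 18
Reactants: 24 (1S,2Z,4S,6E,10S,11S)-erythro epoxy alcohol (7-CH2OTBDPS); 25 3-methylbut-2-enoic acid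
Product: 26 (1R,2Z,4S,6E,10S,11R)-senecioate (7-CH2OTBDPS)
Conditions: PPh3, DIAD, toluene, 0 °C → rt
Reagents that add atoms: none
Why: Mitsunobu esterification displaces the oxyphosphonium group by senecioate with inversion (1S → 1R, erythro → threo) and installs the ester at the same time; SN2′ attack at C3 is blocked by the quaternary C4 and the tertiary alcohol is inert.

Step 19
Reactants: 26 (1R,2Z,4S,6E,10S,11R)-senecioate (7-CH2OTBDPS)
Product: 27 (1R,2Z,4S,6E,10S,11R)-senecioate with free 7-CH2OH
Conditions: TBAF, AcOH (1:1), THF, 0 °C → rt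
Reagents that add atoms: none
Why: Fluoride cleaves the allylic TBDPS ether, and buffering with acetic acid should keep the ester and the oxirane intact.

Step 20
Reactants: 27 (1R,2Z,4S,6E,10S,11R)-senecioate with free 7-CH2OH
Product: 28 target CNP0164725.3
Conditions: MnO2, CH2Cl2, rt
Reagents that add atoms: none
Why: MnO2 oxidises only the primary allylic alcohol to the enal with retention of olefin geometry, since the tertiary allylic alcohol has no carbinol hydrogen.

**Compound list**

1 | (S)-5-(trityloxymethyl)dihydrofuran-2(3H)-one | O=C1O[C@H](COC(c2ccccc2)(c2ccccc2)c2ccccc2)CC1 | starting material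
2 | (3R,5S)-3-allyl-5-(trityloxymethyl)dihydrofuran-2(3H)-one | O=C1O[C@H](COC(c2ccccc2)(c2ccccc2)c2ccccc2)C[C@H]1CC=C | intermediate
3 | (3S,5S)-3-allyl-3-methyl-5-(trityloxymethyl)dihydrofuran-2(3H)-one | O=C1O[C@H](COC(c2ccccc2)(c2ccccc2)c2ccccc2)C[C@]1(C)CC=C | intermediate
4 | (3S,5S)-3-allyl-5-(hydroxymethyl)-3-methyldihydrofuran-2(3H)-one | O=C1O[C@H](CO)C[C@]1(C)CC=C | intermediate
5 | 2-methylbut-3-en-2-ol | C=CC(C)(C)O | starting material
6 | (3S,5S)-5-(hydroxymethyl)-3-[(2E)-4-hydroxy-4-methylpent-2-en-1-yl]-3-methyldihydrofuran-2(3H)-one | O=C1O[C@H](CO)C[C@]1(C)C/C=C/C(C)(C)O | intermediate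
7 | (3S,5S)-5-(hydroxymethyl)-3-[(2E)-4-hydroxy-4-methylpent-2-en-1-yl]-3-methyltetrahydrofuran-2-ol (lactol, both anomers) | OC1O[C@H](CO)C[C@]1(C)C/C=C/C(C)(C)O | intermediate
8 | (2S,4S,6E)-4-ethynyl-4,8-dimethylnon-6-ene-1,2,8-triol | C#C[C@@](C)(C/C=C/C(C)(C)O)C[C@H](O)CO | intermediate
9 | (3S,5E)-3-ethynyl-7-hydroxy-3,7-dimethyloct-5-enal | C#C[C@@](C)(C/C=C/C(C)(C)O)CC=O | intermediate
10 | ethyl (triphenyl-λ5-phosphanylidene)acetate | CCOC(=O)C=P(c1ccccc1)(c1ccccc1)c1ccccc1 | starting material
11 | tert-butyl(3-iodopropoxy)dimethylsilane | CC(C)(C)[Si](C)(C)OCCCI | starting material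
12 | {5-[(tert-butyldimethylsilyl)oxy]-1-ethoxy-1-oxopentan-2-yl}triphenylphosphonium iodide | CCOC(=O)C(CCCO[Si](C)(C)C(C)(C)C)[P+](c1ccccc1)(c1ccccc1)c1ccccc1.[I-] | intermediate (not isolated)
13 | ethyl 5-[(tert-butyldimethylsilyl)oxy]-2-(triphenyl-λ5-phosphanylidene)pentanoate | CCOC(=O)C(CCCO[Si](C)(C)C(C)(C)C)=P(c1ccccc1)(c1ccccc1)c1ccccc1 | intermediate
14 | ethyl (2E,5S,7E)-2-{3-[(tert-butyldimethylsilyl)oxy]propyl}-5-ethynyl-9-hydroxy-5,9-dimethyldeca-2,7-dienoate | C#C[C@@](C)(C/C=C/C(C)(C)O)C/C=C(/C(=O)OCC)CCCO[Si](C)(C)C(C)(C)C | intermediate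
15 | (2E,5S,7E)-2-{3-[(tert-butyldimethylsilyl)oxy]propyl}-5-ethynyl-5,9-dimethyldeca-2,7-diene-1,9-diol | C#C[C@@](C)(C/C=C/C(C)(C)O)C/C=C(/CO)CCCO[Si](C)(C)C(C)(C)C | intermediate
16 | 1-O-(tert-butyldiphenylsilyl) ether of 15 (tertiary alcohol free; primary OTBS; terminal alkyne) | C#C[C@@](C)(C/C=C/C(C)(C)O)C/C=C(/CO[Si](c1ccccc1)(c1ccccc1)C(C)(C)C)CCCO[Si](C)(C)C(C)(C)C | intermediate
17 | 2-chloropropanal (racemic) | CC(Cl)C=O | starting material
18 | (4S)-seco-chain propargylic chlorohydrin CH3CHCl–CH(OH)–C≡C–C4(CH3)(side chain)–CH2–CH=C(CH2OTBDPS)–(CH2)3–OTBS (mixture at C1 and C11) | CC(Cl)C(O)C#C[C@@](C)(C/C=C/C(C)(C)O)C/C=C(/CO[Si](c1ccccc1)(c1ccccc1)C(C)(C)C)CCCO[Si](C)(C)C(C)(C)C | intermediate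
19 | (2Z,4S)-seco-chain allylic chlorohydrin (7-CH2OTBDPS; 10-OTBS; mixture at C1 and C11) | CC(Cl)C(O)/C=C\[C@@](C)(C/C=C/C(C)(C)O)C/C=C(/CO[Si](c1ccccc1)(c1ccccc1)C(C)(C)C)CCCO[Si](C)(C)C(C)(C)C | intermediate
20 | (2Z,4S)-seco-chain 1,10-diol (11-chloro; 7-CH2OTBDPS; tertiary alcohol free) | CC(Cl)C(O)/C=C\[C@@](C)(C/C=C/C(C)(C)O)C/C=C(/CO[Si](c1ccccc1)(c1ccccc1)C(C)(C)C)CCCO | intermediate
21 | (2Z,4S)-11-chloro-1-oxo seco-chain aldehyde CH3CHCl–C(=O)–CH=CH–C4–CH2–CH=C(CH2OTBDPS)–CH2CH2–CHO (mixture at C11) | CC(Cl)C(=O)/C=C\[C@@](C)(C/C=C/C(C)(C)O)C/C=C(/CO[Si](c1ccccc1)(c1ccccc1)C(C)(C)C)CCC=O | intermediate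
22 | (2Z,4S,6E,10S,11S)-11-chloro-10-hydroxy macrocyclic enone (chlorohydrin aldolate, shown protonated) | O=C1/C=C\[C@@](C)(C/C=C/C(C)(C)O)C/C=C(/CO[Si](c2ccccc2)(c2ccccc2)C(C)(C)C)CC[C@H](O)[C@]1(C)Cl | intermediate (not isolated)
23 | (2Z,4S,6E,10S,11R)-10,11-epoxy macrocyclic enone (C1 ketone; 7-CH2OTBDPS) | O=C1/C=C\[C@@](C)(C/C=C/C(C)(C)O)C/C=C(/CO[Si](c3ccccc3)(c3ccccc3)C(C)(C)C)CC[C@@H]2O[C@]21C | intermediate
24 | (1S,2Z,4S,6E,10S,11S)-erythro epoxy alcohol (7-CH2OTBDPS) | O[C@H]1/C=C\[C@@](C)(C/C=C/C(C)(C)O)C/C=C(/CO[Si](c3ccccc3)(c3ccccc3)C(C)(C)C)CC[C@@H]2O[C@]21C | intermediate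
25 | 3-methylbut-2-enoic acid (senecioic acid) | CC(C)=CC(=O)O | starting material
26 | (1R,2Z,4S,6E,10S,11R)-senecioate (7-CH2OTBDPS) | CC(C)=CC(=O)O[C@@H]1/C=C\[C@@](C)(C/C=C/C(C)(C)O)C/C=C(/CO[Si](c3ccccc3)(c3ccccc3)C(C)(C)C)CC[C@@H]2O[C@]21C | intermediate
27 | (1R,2Z,4S,6E,10S,11R)-senecioate with free 7-CH2OH | CC(C)=CC(=O)O[C@@H]1/C=C\[C@@](C)(C/C=C/C(C)(C)O)C/C=C(/CO)CC[C@@H]2O[C@]21C | intermediate
28 | CNP0164725.3: (1R,2Z,4S,6E,10S,11R)-10,11-epoxy-7-formyl-4-[(2E)-4-hydroxy-4-methylpent-2-en-1-yl]-4,11-dimethylcycloundeca-2,6-dien-1-yl 3-methylbut-2-enoate (locants of the overview) | CC(C)=CC(=O)O[C@@H]1/C=C\[C@@](C)(C/C=C/C(C)(C)O)C/C=C(/C=O)CC[C@@H]2O[C@]21C | target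

**Totals and risks**

Total step count: 20. Longest linear sequence: 19 steps (steps 1–7 and 9–20, from 1); step 8 is a one-step side branch.

Most likely to fail, step 16 (Proposed new method): intermolecular aldol oligomerisation may outrun ring closure, the cisoid aldolate may close to the cis-fused oxirane, the ammonium ion pair may discriminate the π-faces poorly (giving the diastereomeric series relative to C4), or base may equilibrate the Z-enone. The fallback uses known reactions in three operations, sets out from 21 and returns at 23. Slow addition of 21 to SmI2 (2.2 equiv) in THF at −78 °C under high dilution should reduce the C–Cl bond to the samarium enolate, which closes the carbocycle by a Reformatsky-type aldol addition to the C10 aldehyde and gives the macrocyclic β-hydroxy ketone F1. MsCl/Et3N followed by DBU should dehydrate it to the cross-conjugated (2Z,6E,10E)-macrocyclic dienone F2. Nucleophilic (Weitz–Scheffer) epoxidation with t-BuOOH under cinchoninium or cinchonidinium phase-transfer catalysis with the salt giving the (10S,11R) oxirane (or t-BuOOH/DBU with separation of diastereomers) should attack only the C10=C11 enone, because the β-carbon C3 of the other enone is neopentylic, and this returns the route to 23.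

Step 18: the SN2 displacement at a carbinol flanked by a fully substituted oxirane carbon may be slow with the weakly acidic senecioic acid, so that elimination, retention through an ion pair or no reaction takes over. The fallback replaces substrate control plus inversion by reagent control plus retention; it sets out from 23 (bypassing steps 17 and 18) and returns at 26. Oxazaborolidine-catalysed (Corey–Bakshi–Shibata) reduction with catecholborane at −78 °C, with the catalyst enantiomer chosen to override the chelation bias ((S)-Me-CBS if the oxirane-bearing quaternary carbon acts as the large carbonyl substituent), should give the threo (1R) epoxy alcohol F3. Acylation with 3-methylbut-2-enoic anhydride, DMAP and Et3N then proceeds with retention to 26.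

Step 12: the lithium chlorohydrin alkoxide may close to an oxirane on warming, and the α-chloro aldehyde may enolise or self-condense under the basic conditions, giving low conversion. The fallback avoids the alkoxide by changing the electrophile; it sets out from 16 and returns at 18. The dilithio derivative of 16 is acylated with 2-chloro-N-methoxy-N-methylpropanamide (stable tetrahedral intermediate) to the α-chloro ynone F4. Luche reduction (NaBH4, CeCl3·7H2O, MeOH, −78 °C) then gives 18, again as an inconsequential mixture of isomers.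

**Further compounds**

F1 | step 16 | (2Z,4S,6E)-10-hydroxy-11-methyl macrocyclic enone (β-hydroxy ketone; 7-CH2OTBDPS; mixture at C10/C11) | O=C1/C=C\[C@@](C)(C/C=C/C(C)(C)O)C/C=C(/CO[Si](c2ccccc2)(c2ccccc2)C(C)(C)C)CCC(O)C1C
F2 | step 16 | (2Z,4S,6E,10E)-macrocyclic cross-conjugated dienone (7-CH2OTBDPS) | O=C1/C=C\[C@@](C)(C/C=C/C(C)(C)O)C/C=C(/CO[Si](c2ccccc2)(c2ccccc2)C(C)(C)C)CC/C=C1\C
F3 | step 18 | (1R,2Z,4S,6E,10S,11S)-threo epoxy alcohol (7-CH2OTBDPS) | O[C@@H]1/C=C\[C@@](C)(C/C=C/C(C)(C)O)C/C=C(/CO[Si](c3ccccc3)(c3ccccc3)C(C)(C)C)CC[C@@H]2O[C@]21C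
F4 | step 12 | (4S)-seco-chain α-chloro ynone CH3CHCl–C(=O)–C≡C–C4 (7-CH2OTBDPS; 10-OTBS) | CC(Cl)C(=O)C#C[C@@](C)(C/C=C/C(C)(C)O)C/C=C(/CO[Si](c1ccccc1)(c1ccccc1)C(C)(C)C)CCCO[Si](C)(C)C(C)(C)C
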